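Its constants were drawn at random within sensible limits; the rest is arithmetic.

If you want the most intermediate from a flask that makes it from substrate and spends it on target, you read it at the moment the making falls behind the spending.

| flask | substrate | temperature | time |
|---|---|---|---|
| Friday's | 0.20 mM | 5 °C | 1.0 min |
| Sunday's | 0.20 mM | −10 °C | 1.0 min |
| Tuesday's | 0.20 mM | 20 °C | 1.0 min |

    substrate ⇌ intermediate (K1 = 0.73, k1 = 0.0871 s⁻¹, Ea1 = 70.0 kJ mol⁻¹, ΔH1 = −33.0 kJ mol⁻¹)
    intermediate → target (k2 = 0.153 s⁻¹, Ea2 = 72.0 kJ mol⁻¹)
    substrate + target → side product (k3 = 235 L mol⁻¹ s⁻¹, Ea3 = 37.0 kJ mol⁻¹)
    (constants at 20 °C)

- a species is counted by the substrate in it: one side product counts as two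
- at 20 °C the constants are as listed, elsewhere as the activation energies and enthalpies make them

- the best flask by amount of intermediate, in percent of the substrate charged; "all alike" if 1.5 percentage points covers them all (Friday's / Sunday's / Tuesday's / all alike)
- amount of intermediate at the end, in percent of the substrate charged, Friday's
- amount of intermediate at the end, in percent of the substrate charged, Sunday's
- amount of intermediate at the end, in percent of the substrate charged, Tuesday's

You can fold the time and the temperature into one number. Take the forward constant of the first step at the flask's temperature and multiply it by the reading time. That constant grows by a factor of 26 from the coldest flask to the hottest, so Tuesday's gets 5.23 and Sunday's 0.198. Friday's temperature stands midway between theirs, so I take the geometric mean of the two constants, and Friday's gets 1.02. This is the clock number, a Damköhler number: the count of substrate lifetimes a flask is given before it is read.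

The second step runs 1.76 times as fast as the first at 20 °C, and that ratio changes by a factor of 1.10 from the coldest flask to the hottest, so I use it for each flask. A plain chain then peaks at a clock number of 0.745. Sunday's clock number is smaller than that. Friday's clock number is larger than that, and Tuesday's clock number is larger too. The chain picks Friday's. It gives 15.1% for Sunday's and 0.697% for Tuesday's.

One number is not enough for the height of Friday's, though. At 20 °C, the temperature of Tuesday's, falling back runs at 1.37 of the forward constant, and the third step at the charged [substrate] runs at 0.540 of it, and the clock number holds neither. So for Friday's I venture only an upper estimate, 25.7%.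

The forecast chose Friday's, with 20.2% for Friday's, 14.9% for Sunday's and 1.1% for Tuesday's, starting from “The side reaction is minor when cold”. Its Friday's figure stands lower than my upper estimate.

The simulation gives Friday's as the best flask, with 20.2% there, 14.9% in Sunday's and 1.04% in Tuesday's. At 1.00 min in Friday's, intermediate is made at 0.676 of the rate at which it is used up, each step taken net, so that flask is past its peak, where its clock number of 1.02 against 0.745 placed it. Read the same flask at 1.5 min and the clock number grows to 1.53, further past the peak, and the intermediate there stands at 13.8%.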